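## Retrosynthetic overview

1. The target is a 33-membered lactone without stereocentres (C1 = carbonyl carbon, C2–C32 = the 31 ring CH2 groups, ring oxygen on C32); it is traced back to the ring olefin C14=C15 by hydrogenation.
2. The ring olefin comes from ring-closing olefin metathesis that forms C14–C15 in the acyclic diene ester nonadec-18-en-1-yl pentadec-14-enoate. This is the only ring of the route, closed in the penultimate step.
3. Enabling feature: C14–C15 lies inside the unbranched, unfunctionalised polymethylene arc C2–C32 of the strain-free 33-membered ring, 12 CH2 groups from the C1 carbonyl and 17 CH2 groups from the ring oxygen. Two terminal vinyl groups can therefore meet there without ester chelation, and the olefin geometry is erased by hydrogenation.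
4. The diene ester comes from Steglich esterification of pentadec-14-enoic acid with nonadec-18-en-1-ol.
5. Both halves come from one Grignard reagent, oct-7-en-1-ylmagnesium bromide, coupled under Li2CuCl4 catalysis with 7-bromoheptanoic acid and with 11-bromoundecan-1-ol.

Key step: step 5

Remark on the chemistry: the Grignard reagent 2 is prepared once as a titrated THF solution and divided between steps 2 and 3. The ring olefin 10 is expected as an E/Z mixture, which is of no consequence because step 6 saturates it.

## Route

Step 1
Reactants: 1 8-bromooct-1-ene
Product: 2 oct-7-en-1-ylmagnesium bromide (titrated THF solution)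
Conditions: Mg turnings (1.2 equiv), iodine (cat.), THF, 40 °C
Reagents that add atoms: magnesium, [Mg]
Why: Grignard formation by insertion of magnesium into the primary C–Br bond; the oct-7-enyl chain is too long for radical cyclisation onto the vinyl group during insertion, so the terminal alkene should be retained.

Step 2
Reactants: 3 7-bromoheptanoic acid; 2 oct-7-en-1-ylmagnesium bromide
Product: 5 pentadec-14-enoic acid, via chloromagnesium 7-bromoheptanoate 4 (not isolated)
Conditions: MeMgCl (1.0 equiv), THF, −20 °C; then Li2CuCl4 (3 mol %), 2 (1.3 equiv), −20 °C to rt; aq. HCl work-up
Reagents that add atoms: none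
Why: Kochi-type Li2CuCl4-catalysed sp3–sp3 cross-coupling of a primary alkyl Grignard reagent with a primary bromide, run on the chloromagnesium carboxylate so that the acidic proton is removed beforehand by the sacrificial MeMgCl and the carboxylate stays inert at low temperature; neutral homocoupling hydrocarbon should be removed by acid–base extraction.

Step 3
Reactants: 6 11-bromoundecan-1-ol; 2 oct-7-en-1-ylmagnesium bromide
Product: 8 nonadec-18-en-1-ol, via chloromagnesium 11-bromoundecan-1-olate 7 (not isolated)
Conditions: MeMgCl (1.0 equiv), THF, −20 °C; then Li2CuCl4 (3 mol %), 2 (1.3 equiv), −20 °C to rt; aq. HCl work-up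
Reagents that add atoms: none
Why: the same Kochi-type Li2CuCl4-catalysed alkyl–alkyl coupling, here on the magnesium alkoxide of the bromo alcohol, which is unreactive towards the Grignard reagent, so that only the primary C–Br bond should be substituted.

Step 4
Reactants: 5 pentadec-14-enoic acid; 8 nonadec-18-en-1-ol
Product: 9 nonadec-18-en-1-yl pentadec-14-enoate
Conditions: DCC (1.1 equiv), DMAP (0.1 equiv), CH2Cl2, 0 °C to rt
Reagents that add atoms: none
Why: Steglich esterification (carbodiimide activation with DMAP acyl transfer) of an unhindered acid with an unhindered primary alcohol; the two terminal alkenes are inert under these conditions.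

Step 5
Reactants: 9 nonadec-18-en-1-yl pentadec-14-enoate
Product: 10 oxacyclotritriacont-15-en-2-one (E/Z mixture)
Conditions: second-generation Grubbs catalyst RuCl2(=CHPh)(PCy3)(H2IMes) (5 mol %), 1,4-benzoquinone (10 mol %), CH2Cl2, slow addition of 9 to about 1 mM, 40 °C, Ar sparge; then ethyl vinyl ether
Reagents that add atoms: none
Why: Ring-closing olefin metathesis: the ruthenium benzylidene exchanges onto one terminal vinyl group of 9, and the resulting alkylidene adds [2+2] to the other vinyl group to give a ruthenacyclobutane whose cycloreversion forms the C14=C15 bond (C1 = lactone carbonyl carbon) and expels ethylene. The closest known reaction type is the macrocyclic ring-closing metathesis of ω-alkenyl ω-alkenoates to large-ring musk lactones and to rings of thirty and more members. The only ring, the 33-membered lactone, is closed end to end between the two terminal CH= carbons as a macrocyclisation under ring–chain equilibrium, not by attack on a preformed ring. No stereocentre is created, and the geometry of the new C14=C15 bond (E expected to predominate under thermodynamic control) needs no control because step 6 removes it. The selectivities needed are closure over acyclic diene metathesis oligomerisation and the absence of double-bond migration before closure, which would end in ring-contracted homologues; the first should be secured by slow addition to about 1 mM with removal of ethylene, under which reversible metathesis lets oligomers back-bite into the strain-free ring, and the second by 1,4-benzoquinone, which intercepts ruthenium hydrides. In the substrate both olefins are unhindered monosubstituted vinyl groups and the only Lewis-basic group, the ester, is 12 and 17 methylenes away, so that no carbonyl chelate can tie up the carbene.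

Step 6
Reactants: 10 oxacyclotritriacont-15-en-2-one (E/Z mixture)
Product: 11 oxacyclotritriacontan-2-one (32-dotriacontanolide)
Conditions: H2 (1 atm), 10 wt % Pd/C, EtOAc/THF, rt
Reagents that add atoms: none
Why: heterogeneous catalytic hydrogenation of an unhindered disubstituted olefin, which should saturate both geometric isomers to the same product and leave the lactone untouched.

## Compound list

1 | 8-bromooct-1-ene | C=CCCCCCCBr | starting material
2 | oct-7-en-1-ylmagnesium bromide | C=CCCCCCC[Mg]Br | intermediate
3 | 7-bromoheptanoic acid | OC(=O)CCCCCCBr | starting material
4 | chloromagnesium 7-bromoheptanoate | BrCCCCCCC(=O)O[Mg]Cl | intermediate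
5 | pentadec-14-enoic acid | C=CCCCCCCCCCCCCC(=O)O | intermediate
6 | 11-bromoundecan-1-ol | OCCCCCCCCCCCBr | starting material
7 | chloromagnesium 11-bromoundecan-1-olate | Cl[Mg]OCCCCCCCCCCCBr | intermediate
8 | nonadec-18-en-1-ol | C=CCCCCCCCCCCCCCCCCCO | intermediate
9 | nonadec-18-en-1-yl pentadec-14-enoate | C=CCCCCCCCCCCCCC(=O)OCCCCCCCCCCCCCCCCCC=C | intermediate
10 | (15E/Z)-oxacyclotritriacont-15-en-2-one (mixture of olefin isomers, E isomer drawn) | O=C1CCCCCCCCCCCC/C=C/CCCCCCCCCCCCCCCCCO1 | intermediate
11 | oxacyclotritriacontan-2-one (32-dotriacontanolide; no stereocentre) | O=C1CCCCCCCCCCCCCCCCCCCCCCCCCCCCCCCO1 | target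

## Step count and risks

Total step count: 6. Longest linear sequence: 5 steps (steps 1, 2, 4, 5, 6, or equally 1, 3, 4, 5, 6).

Steps most likely to fail:

Step 5. Intermolecular acyclic diene metathesis may outrun ring closure and lead to oligomers, and double-bond migration before closure may lead to ring-contracted lactones that are hard to separate after hydrogenation. The fallback sets out from 5 and 8 and comes back to the route at 11; it makes the C14–C15 bond intermolecularly and closes the ring at the lactone C–O bond instead. Cross-metathesis of 8 with an excess of 5 (second-generation Grubbs catalyst RuCl2(=CHPh)(PCy3)(H2IMes), CH2Cl2, 40 °C) should give (14E/Z)-32-hydroxydotriacont-14-enoic acid F1, separable from the symmetrical diacid and diol homodimers by polarity. Hydrogenation (H2, Pd/C, THF) should give 32-hydroxydotriacontanoic acid F2. Yamaguchi macrolactonisation should then deliver 11: 2,4,6-trichlorobenzoyl chloride and Et3N in THF at rt give 2,4,6-trichlorobenzoic 32-hydroxydotriacontanoic anhydride F3, which is added slowly to DMAP in toluene at reflux under high dilution.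

Step 3. The magnesium alkoxide may precipitate, and any incompletely deprotonated hydroxyl would quench the Grignard reagent, so that reduction and Wurtz-type homocoupling take the place of cross-coupling. The fallback sets out from 6 and comes back at 8 by masking the hydroxyl before the coupling. Silylation (TBSCl, imidazole, DMF, rt) should give (11-bromoundecyl)oxy(tert-butyl)dimethylsilane F4. Li2CuCl4-catalysed coupling with 2 (THF, −10 °C to rt) should give tert-butyldimethyl(nonadec-18-en-1-yloxy)silane F5. Methanolysis (camphorsulfonic acid cat., MeOH/CH2Cl2, rt) should release 8.

Step 2. The sparingly soluble magnesium carboxylate may couple sluggishly, leaving homocoupling of 2 and attack of the Grignard reagent on the carboxylate on warming as the main processes. The fallback sets out from 3 and comes back at 5 by running the coupling at the ester stage. Fischer esterification (MeOH, H2SO4 cat., reflux) should give methyl 7-bromoheptanoate F6. Coupling with 2 under Li2CuCl4 catalysis with N-methylpyrrolidone as co-solvent (THF, 0 °C), conditions under which esters are tolerated, should give methyl pentadec-14-enoate F7. Saponification (LiOH, THF/H2O; then aq. HCl) should give 5.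

Further compounds
F1 | step 5 | (14E/Z)-32-hydroxydotriacont-14-enoic acid (E isomer drawn) | OC(=O)CCCCCCCCCCCC/C=C/CCCCCCCCCCCCCCCCCO
F2 | step 5 | 32-hydroxydotriacontanoic acid | OC(=O)CCCCCCCCCCCCCCCCCCCCCCCCCCCCCCCO
F3 | step 5 | 2,4,6-trichlorobenzoic 32-hydroxydotriacontanoic anhydride | OCCCCCCCCCCCCCCCCCCCCCCCCCCCCCCCC(=O)OC(=O)c1c(Cl)cc(Cl)cc1Cl
F4 | step 3 | (11-bromoundecyl)oxy(tert-butyl)dimethylsilane | BrCCCCCCCCCCCO[Si](C)(C)C(C)(C)C
F5 | step 3 | tert-butyldimethyl(nonadec-18-en-1-yloxy)silane | C=CCCCCCCCCCCCCCCCCCO[Si](C)(C)C(C)(C)C
F6 | step 2 | methyl 7-bromoheptanoate | COC(=O)CCCCCCBr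
F7 | step 2 | methyl pentadec-14-enoate | C=CCCCCCCCCCCCCC(=O)OC
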